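The target oxolane is numbered O1, C2 (aryl), C3 (CH2OH), C4 (aroyl), C5. Because C4 bears the aroyl carbon and C3 bears both the C2 carbinol carbon and the hydroxymethyl arm, the chain C5–C4–C3–CH2OH is read as a chiral 5-alkoxybutenolide (acetal carbon, β-carbon, α-carbon, carbonyl carbon). One three-component operation joins a lithiated aryl dithiane (a masked aroyl anion) to the β-carbon and an aryl aldehyde to the α-carbon. It forms C4–C(aroyl) and C2–C3 and takes the absolute configuration from a menthyl acetal. The precursors are the dithiane of O-benzylisovanillin, the same aldehyde and (5R)-5-(l-menthyloxy)furan-2(5H)-one; reduction and a lactone-to-oxolane ring switch follow.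

Key step: step 4

Remark: the carbinol centre made in the key step is not relied upon; it is drawn as one epimer, an epimeric mixture would be carried on, and the centre is erased and reset in the cationic ring closure.
Remark: the supplied structures were checked and are consistent; the key step leaves the aroyl-bearing carbon with the configuration opposite to the target, which is why an equilibration α to the ketone is part of the route.
Remark: the menthyloxyfuranone is also offered by suppliers; it is made here in two steps so that the route does not depend on that.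

Step 1
Reactants: 1 O-benzylisovanillin (3-benzyloxy-4-methoxybenzaldehyde); 2 propane-1,3-dithiol
Product: 3 2-(3-benzyloxy-4-methoxyphenyl)-1,3-dithiane
Conditions: BF3·OEt2 (0.2 equiv), CH2Cl2, 0 °C to rt
Reagents that add atoms: none
Why: Lewis-acid-catalysed dithioacetalisation of an aromatic aldehyde is dependable, the aryl benzyl and methyl ethers tolerate catalytic BF3·OEt2 at this temperature, and no stereocentre is formed.

Step 2
Reactants: 4 furfural
Product: 5 5-hydroxyfuran-2(5H)-one (racemic cyclic hemiacylal)
Conditions: O2, visible light, rose bengal (cat.), MeOH, rt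
Reagents that add atoms: dioxygen O=O
Why: Sensitised photooxygenation, in which singlet oxygen adds [4+2] across the furan and methanolysis of the endoperoxide expels the formyl carbon as methyl formate, should deliver the hydroxybutenolide, whose single stereocentre is labile and needs no control.

Step 3
Reactants: 5 5-hydroxyfuran-2(5H)-one; 6 (−)-menthol
Product: 8 (5R)-5-[(1R,2S,5R)-menthyloxy]furan-2(5H)-one, via (5S)-menthyloxyfuranone epimer 7 (not isolated)
Conditions: p-TsOH·H2O (cat.), toluene, reflux with azeotropic removal of water; crystallisation from petroleum ether; mother liquor re-equilibrated with p-TsOH and recrystallised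
Reagents that add atoms: none
Why: Acid-catalysed acetalisation of the hemiacylal with the secondary alcohol gives both acetal epimers, and because the acetal carbon epimerises through the ring oxocarbenium ion under the same acid, crystallisation of the less soluble (5R)-epimer should drain epimer 7 into 8 (crystallisation-driven equilibration) while the menthol centres stay untouched.

Step 4
Reactants: 3 2-(3-benzyloxy-4-methoxyphenyl)-1,3-dithiane; 8 (5R)-5-[(1R,2S,5R)-menthyloxy]furan-2(5H)-one; 1 O-benzylisovanillin
Product: 11 (3S,4R,5R)-4-[2-(3-benzyloxy-4-methoxyphenyl)-1,3-dithian-2-yl]-3-[(S)-(3-benzyloxy-4-methoxyphenyl)(hydroxy)methyl]-5-[(1R,2S,5R)-menthyloxy]dihydrofuran-2(3H)-one, via 2-lithio-2-(3-benzyloxy-4-methoxyphenyl)-1,3-dithiane 9 (not isolated), via lithium lactone enolate 10 (not isolated)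
Conditions: n-BuLi, THF, −78 to −30 °C; 8, −78 °C; 1, −78 °C; aq NH4Cl at −78 °C
Reagents that add atoms: none
Why: n-BuLi removes the benzylic dithiane proton to give the sulfur-stabilised carbanion 9, a masked aroyl anion, which adds in Michael fashion to the β-carbon of butenolide 8 to give lithium enolate 10; this enolate is then intercepted at carbon by aldehyde 1 in an aldol addition, so the C4–C(aroyl) and C2–C3 bonds of the target arise in one flask. The closest known reaction type is the tandem conjugate addition–aldol coupling of lithiated 2-aryl-1,3-dithianes with butenolides and aldehydes that is used for lignan lactones. No ring is closed, and the lactone and the dithiane ring are carried through unchanged. The lactone C4 centre is set by the C5 menthyloxy group, which blocks its own face so that 9 enters anti; the C3 centre is set by the bulky new C4 dithianyl group, which sends the aldehyde to the opposite face and gives the 3,4-trans lactone; the carbinol centre is only weakly biased by the lithium-bridged aldol transition state and is not relied upon. The step needs 1,4- over 1,2-addition, which the soft, hindered, charge-delocalised dithianyl anion and the unhindered β-carbon should secure, and it needs the aldolate to be kept from retro-aldol cleavage, which the quench at −78 °C should secure.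

Step 5
Reactants: 11 lactone acetal from step 4
Product: 12 (1S,2R,3R)-1-(3-benzyloxy-4-methoxyphenyl)-3-[2-(3-benzyloxy-4-methoxyphenyl)-1,3-dithian-2-yl]-2-(hydroxymethyl)butane-1,4-diol
Conditions: LiAlH4, THF, 0 °C to rt; aq NaOH work-up
Reagents that add atoms: none
Why: Hydride reduction of the lactone opens the ring, the liberated hemiacetal alkoxide expels menthoxide and the resulting aldehyde is reduced as well, so both oxygenated termini should become CH2OH (ester and masked aldehyde reduction) while the dithiane, the benzyl ethers and the two backbone stereocentres are untouched.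

Step 6
Reactants: 12 triol
Product: 13 [(2S,3R,4R)-2-(3-benzyloxy-4-methoxyphenyl)-4-[2-(3-benzyloxy-4-methoxyphenyl)-1,3-dithian-2-yl]oxolan-3-yl]methanol
Conditions: (+)-10-camphorsulfonic acid (0.1 equiv), CH2Cl2, 0 °C, short reaction time; Et3N quench
Reagents that add atoms: none
Why: Acid-catalysed dehydrative cycloetherification through the para-methoxy-stabilised benzylic cation (SN1), which only the C5 hydroxyl can trap in a five-membered ring (the C3 hydroxymethyl arm could only form an oxetane), should close O1–C2, with the aryl group taking the position trans to the C3 arm under reversible ionisation so that both carbinol epimers of 12 converge on one C2 configuration.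

Step 7
Reactants: 13 oxolane alcohol
Product: 14 tert-butyl{[(2S,3R,4R)-2-(3-benzyloxy-4-methoxyphenyl)-4-[2-(3-benzyloxy-4-methoxyphenyl)-1,3-dithian-2-yl]oxolan-3-yl]methoxy}dimethylsilane
Conditions: TBSCl, imidazole, DMF, rt
Reagents that add atoms: tert-butyldimethylsilyl chloride CC(C)(C)[Si](C)(C)Cl
Why: Standard silylation of the only free (primary) hydroxyl, which must be masked so that it can neither form a bicyclic hemiketal with the cis ketone unveiled next nor act as a nucleophile during the base equilibration.

Step 8
Reactants: 14 silyl ether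
Product: 15 (2S,3R,4R)-4-(3-benzyloxy-4-methoxybenzoyl)-2-(3-benzyloxy-4-methoxyphenyl)-3-[(tert-butyldimethylsilyloxy)methyl]oxolane (aroyl cis to the silyloxymethyl arm)
Conditions: MeI, CaCO3, MeCN/H2O (4:1), 45 °C
Reagents that add atoms: water O
Why: Alkylative dithioacetal hydrolysis, in which S-methylation opens the ring to an aryl-stabilised thionium ion that water captures, should release the aryl ketone, with CaCO3 buffering the HI so that the silyl ether and the cyclic benzylic ether survive; any partial epimerisation at C4 is harmless because step 9 equilibrates that centre.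

Step 9
Reactants: 15 cis ketone
Product: 16 (2S,3R,4S)-4-(3-benzyloxy-4-methoxybenzoyl)-2-(3-benzyloxy-4-methoxyphenyl)-3-[(tert-butyldimethylsilyloxy)methyl]oxolane (all-trans)
Conditions: K2CO3, MeOH/THF, rt
Reagents that add atoms: none
Why: Base-mediated thermodynamic epimerisation through the ketone enolate should move the aroyl group off the face of the C3 arm and give the more stable 3,4-trans isomer, C2 and C3 carry no acidic hydrogen, and ring opening by β-elimination of O1 would be the reverse of a 5-endo-trig closure and is stereoelectronically disfavoured.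

Step 10
Reactants: 16 all-trans silyl ether
Product: 17 (2S,3R,4S)-4-(3-benzyloxy-4-methoxybenzoyl)-2-(3-benzyloxy-4-methoxyphenyl)-3-(hydroxymethyl)oxolane
Conditions: TBAF, AcOH (1:1), THF, 0 °C to rt
Reagents that add atoms: none
Why: Fluoride-induced cleavage of the silicon–oxygen bond under acetic acid buffering keeps the medium non-basic, so the C4 centre should not move, and the trans arrangement prevents the freed hydroxyl from closing onto the ketone.

Step 11
Reactants: 17 dibenzyl ether
Product: 18 (2S,3R,4S)-4-(3-hydroxy-4-methoxybenzoyl)-2-(3-hydroxy-4-methoxyphenyl)-3-(hydroxymethyl)oxolane (target CNP0234761.1)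
Conditions: H2 (1 atm), Pd/C (10 wt%), EtOAc, rt, stopped at full conversion
Reagents that add atoms: none
Why: Catalytic hydrogenolysis of aryl benzyl ethers in neutral ethyl acetate is expected to be much faster than reduction of the electron-rich aryl ketone or cleavage of the cyclic benzylic C2–O1 bond, and no stereocentre is touched.

Compound list
1 | O-benzylisovanillin (3-benzyloxy-4-methoxybenzaldehyde) | COc1ccc(C=O)cc1OCc1ccccc1 | starting material
2 | propane-1,3-dithiol | SCCCS | starting material
3 | 2-(3-benzyloxy-4-methoxyphenyl)-1,3-dithiane | COc1ccc(C2SCCCS2)cc1OCc1ccccc1 | intermediate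
4 | furfural | O=Cc1ccco1 | starting material
5 | 5-hydroxyfuran-2(5H)-one (racemic) | O=C1C=CC(O)O1 | intermediate
6 | (−)-menthol, (1R,2S,5R)-2-isopropyl-5-methylcyclohexanol | CC(C)[C@@H]1CC[C@@H](C)C[C@H]1O | starting material
7 | (5S)-5-[(1R,2S,5R)-menthyloxy]furan-2(5H)-one | O=C1C=C[C@@H](O[C@@H]2C[C@H](C)CC[C@H]2C(C)C)O1 | intermediate
8 | (5R)-5-[(1R,2S,5R)-menthyloxy]furan-2(5H)-one | O=C1C=C[C@H](O[C@@H]2C[C@H](C)CC[C@H]2C(C)C)O1 | intermediate
9 | 2-lithio-2-(3-benzyloxy-4-methoxyphenyl)-1,3-dithiane | COc1ccc(C2([Li])SCCCS2)cc1OCc1ccccc1 | intermediate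
10 | lithium enolate of (4R,5R)-4-[2-(3-benzyloxy-4-methoxyphenyl)-1,3-dithian-2-yl]-5-[(1R,2S,5R)-menthyloxy]dihydrofuran-2(3H)-one | COc1ccc(C2(SCCCS2)[C@H]3[C@H](O[C@@H]4C[C@H](C)CC[C@H]4C(C)C)OC(O[Li])=C3)cc1OCc1ccccc1 | intermediate
11 | (3S,4R,5R)-4-[2-(3-benzyloxy-4-methoxyphenyl)-1,3-dithian-2-yl]-3-[(S)-(3-benzyloxy-4-methoxyphenyl)(hydroxy)methyl]-5-[(1R,2S,5R)-menthyloxy]dihydrofuran-2(3H)-one | COc1ccc(C2(SCCCS2)[C@H]3[C@H](O[C@@H]4C[C@H](C)CC[C@H]4C(C)C)OC(=O)[C@@H]3[C@H](O)c5ccc(OC)c(OCc6ccccc6)c5)cc1OCc1ccccc1 | intermediate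
12 | (1S,2R,3R)-1-(3-benzyloxy-4-methoxyphenyl)-3-[2-(3-benzyloxy-4-methoxyphenyl)-1,3-dithian-2-yl]-2-(hydroxymethyl)butane-1,4-diol | COc1ccc(C2(SCCCS2)[C@@H](CO)[C@H](CO)[C@H](O)c3ccc(OC)c(OCc4ccccc4)c3)cc1OCc1ccccc1 | intermediate
13 | [(2S,3R,4R)-2-(3-benzyloxy-4-methoxyphenyl)-4-[2-(3-benzyloxy-4-methoxyphenyl)-1,3-dithian-2-yl]oxolan-3-yl]methanol | COc1ccc(C3(SCCCS3)[C@H]2CO[C@H](c4ccc(OC)c(OCc5ccccc5)c4)[C@H]2CO)cc1OCc1ccccc1 | intermediate
14 | tert-butyl{[(2S,3R,4R)-2-(3-benzyloxy-4-methoxyphenyl)-4-[2-(3-benzyloxy-4-methoxyphenyl)-1,3-dithian-2-yl]oxolan-3-yl]methoxy}dimethylsilane | COc1ccc(C3(SCCCS3)[C@H]2CO[C@H](c4ccc(OC)c(OCc5ccccc5)c4)[C@H]2CO[Si](C)(C)C(C)(C)C)cc1OCc1ccccc1 | intermediate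
15 | (2S,3R,4R)-4-(3-benzyloxy-4-methoxybenzoyl)-2-(3-benzyloxy-4-methoxyphenyl)-3-[(tert-butyldimethylsilyloxy)methyl]oxolane | COc1ccc(C(=O)[C@H]2CO[C@H](c3ccc(OC)c(OCc4ccccc4)c3)[C@H]2CO[Si](C)(C)C(C)(C)C)cc1OCc1ccccc1 | intermediate
16 | (2S,3R,4S)-4-(3-benzyloxy-4-methoxybenzoyl)-2-(3-benzyloxy-4-methoxyphenyl)-3-[(tert-butyldimethylsilyloxy)methyl]oxolane | COc1ccc(C(=O)[C@@H]2CO[C@H](c3ccc(OC)c(OCc4ccccc4)c3)[C@H]2CO[Si](C)(C)C(C)(C)C)cc1OCc1ccccc1 | intermediate
17 | (2S,3R,4S)-4-(3-benzyloxy-4-methoxybenzoyl)-2-(3-benzyloxy-4-methoxyphenyl)-3-(hydroxymethyl)oxolane | COc1ccc(C(=O)[C@@H]2CO[C@H](c3ccc(OC)c(OCc4ccccc4)c3)[C@H]2CO)cc1OCc1ccccc1 | intermediate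
18 | (2S,3R,4S)-4-(3-hydroxy-4-methoxybenzoyl)-2-(3-hydroxy-4-methoxyphenyl)-3-(hydroxymethyl)oxolane | COc1ccc(C(=O)[C@@H]2CO[C@H](c3ccc(OC)c(O)c3)[C@H]2CO)cc1O | target

Total step count: 11.
Longest linear sequence: 10 steps (furfural 4 to target 18 through steps 2 to 11); 9 steps from aldehyde 1.

Steps most likely to fail

Step 4. The tandem sequence may suffer from competing 1,2-addition or proton transfer in the first stage, or from retro-aldol loss of the aldehyde before the quench. The fallback separates the two bond formations. It sets out from 3 and 8: anion 9 is added to 8 as before, but the enolate is protonated with aq NH4Cl at −78 °C and the conjugate adduct (4R,5R)-4-[2-(3-benzyloxy-4-methoxyphenyl)-1,3-dithian-2-yl]-5-[(1R,2S,5R)-menthyloxy]dihydrofuran-2(3H)-one F1 is isolated. Its enolate is then regenerated with LDA in THF at −78 °C, transmetallated with ZnCl2 to the less basic zinc enolate and treated with aldehyde 1. The dithianyl group again directs the aldehyde to the opposite face, and the path comes back to the route at 11.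

Step 6. The product ether may re-ionise and be lost to irreversible Friedel–Crafts closure of the benzylic cation onto the electron-rich dithiane-bearing arene (an aryltetralin), or the trans selection at C2 may be incomplete. The fallback avoids the cation by forming O1–C5 instead of O1–C2. It sets out from 12, using the (1S)-carbinol epimer drawn, whose configuration is that of C2 in the target. MsCl (2.2 equiv) in pyridine at 0 °C to rt should mesylate both primary hydroxyls to give (1S,2R,3R)-bis-mesylate of the triol F2. In F2 the remaining benzylic hydroxyl displaces the C5 mesylate (5-exo-tet; attack on the other arm would give an oxetane and is slow), giving with retention at C2 the [(2S,3R,4R)-2-aryl-4-(2-aryl-1,3-dithian-2-yl)oxolan-3-yl]methyl methanesulfonate F3. Displacement with CsOAc and 18-crown-6 in toluene at 80 °C gives the corresponding [(2S,3R,4R)-oxolan-3-yl]methyl acetate F4, and K2CO3 in MeOH removes the acetyl group, so the path comes back to the route at 13.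

Step 8. S-Alkylation at the hindered, fully substituted dithiane may be slow, and prolonged heating may cost the silyl ether. The fallback changes the mode of sulfur activation from alkylation to oxidation. It sets out from 14, which is treated with the trivalent iodine reagent PhI(OCOCF3)2 in MeCN/H2O (9:1) with NaHCO3 at 0 °C. Oxidation at sulfur triggers ring opening and hydrolysis within minutes and the dithiol leaves as the cyclic disulfide. No new compound arises on this path (F0), which comes back to the route at 15.

Further compounds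
F1 | step 4 | (4R,5R)-4-[2-(3-benzyloxy-4-methoxyphenyl)-1,3-dithian-2-yl]-5-[(1R,2S,5R)-menthyloxy]dihydrofuran-2(3H)-one | COc1ccc(C2(SCCCS2)[C@H]3[C@H](O[C@@H]4C[C@H](C)CC[C@H]4C(C)C)OC(=O)C3)cc1OCc1ccccc1
F2 | step 6 | (1S,2R,3R)-1-(3-benzyloxy-4-methoxyphenyl)-3-[2-(3-benzyloxy-4-methoxyphenyl)-1,3-dithian-2-yl]-1-hydroxy-2-(mesyloxymethyl)butan-4-yl methanesulfonate (bis-mesylate of the triol) | COc1ccc(C2(SCCCS2)[C@@H](COS(C)(=O)=O)[C@H](COS(C)(=O)=O)[C@H](O)c3ccc(OC)c(OCc4ccccc4)c3)cc1OCc1ccccc1
F3 | step 6 | [(2S,3R,4R)-2-(3-benzyloxy-4-methoxyphenyl)-4-[2-(3-benzyloxy-4-methoxyphenyl)-1,3-dithian-2-yl]oxolan-3-yl]methyl methanesulfonate | COc1ccc(C3(SCCCS3)[C@H]2CO[C@H](c4ccc(OC)c(OCc5ccccc5)c4)[C@H]2COS(C)(=O)=O)cc1OCc1ccccc1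
F4 | step 6 | [(2S,3R,4R)-2-(3-benzyloxy-4-methoxyphenyl)-4-[2-(3-benzyloxy-4-methoxyphenyl)-1,3-dithian-2-yl]oxolan-3-yl]methyl acetate | COc1ccc(C3(SCCCS3)[C@H]2CO[C@H](c4ccc(OC)c(OCc5ccccc5)c4)[C@H]2COC(C)=O)cc1OCc1ccccc1
F0 | step 8 | none | none
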